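**Assumptions.** Both flavan units in the SMILES are (2R,3S)-2,3-trans with a 3-OH and a B ring bearing 4-OH and 3-O-aryl. The target (C30H26O11) is therefore a 3',3'''-diaryl ether of two (+)-catechin units, and (+)-catechin is the only chiral input. I also assume that a bulky silyl chloride reacts preferentially at the less hindered 4'-OH of a tri-O-benzylcatechin, and that the two regioisomers can be separated.

**Retrosynthetic overview**
1. No ring is formed in this route. The A, B and C rings and all six stereocentres of both halves come intact from two molecules of (+)-catechin.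
2. Disconnect the diaryl ether C3'–O bond by Pd-catalysed C–O coupling of a catechin-derived aryl triflate with the matching free 3'-phenol.
3. Both partners come from one intermediate, 3,5,7-tri-O-benzyl-4'-O-TBDPS-catechin. Its catechol is first masked transiently as a boronate, the other OH groups are benzylated, and the 4'-OH is then silylated selectively.
4. Final order: diaryl ether formation, then fluoride removal of the silyl groups, then hydrogenolysis of the benzyl groups.

**Step 1**
Reactants: 1 (+)-catechin; 2 phenylboronic acid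
Product: 3 catechin 3',4'-O-phenylboronate
Conditions: PhB(OH)2 (1.1 equiv), THF, 4 Å MS, rt
Reagents that add atoms: phenylboronic acid, OB(O)c1ccccc1 (it is removed again in Step 3)
Why: Only the catechol forms a five-membered cyclic boronate. This masks the B ring and keeps the 4'-O⁻ from forming, which would open the way to C2 epimerisation through a quinone methide.

**Step 2**
Reactants: 3; 4 benzyl bromide
Product: 5 3,5,7-tri-O-benzylcatechin 3',4'-O-phenylboronate
Conditions: NaH (3.3 equiv), BnBr (3.3 equiv), TBAI (cat.), DMF, 0 °C to rt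
Reagents that add atoms: benzyl bromide, BrCc1ccccc1
Why: Williamson O-benzylation of the 5-, 7- and 3-OH groups. No stereocentre is touched, and a stable benzyl ether is used so that it can be removed by hydrogenolysis at the end.

**Step 3**
Reactants: 5
Product: 6 3,5,7-tri-O-benzyl-(+)-catechin (free 3',4'-catechol)
Conditions: diethanolamine (1.2 equiv), CH2Cl2/Et2O, rt; filter off the PhB(diethanolamine) adduct
Reagents that add atoms: none
Why: Boronate transesterification. Diethanolamine traps the boron as a B–N chelate and releases the catechol under neutral conditions.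

**Step 4**
Reactants: 6; 7 TBDPSCl
Product: 8 3,5,7-tri-O-benzyl-4'-O-TBDPS-(+)-catechin (3'-OH free)
Conditions: TBDPSCl (1.0 equiv), imidazole (2.5 equiv), DMF, –20 to 0 °C; chromatographic separation of the 3'-O-silyl isomer
Reagents that add atoms: TBDPSCl, CC(C)(C)[Si](Cl)(c1ccccc1)c1ccccc1
Why: Sterically controlled mono-silylation of a catechol at the more accessible 4'-OH. The silyl group leaves a single free 3'-OH and blocks the 4'-O from quinone methide chemistry.

**Step 5**
Reactants: 8 (about half of the batch); 9 N-phenylbis(trifluoromethanesulfonimide)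
Product: 10 3'-O-triflate of 8
Conditions: PhNTf2 (1.2 equiv), Et3N (2 equiv), DMAP (cat.), CH2Cl2, rt
Reagents that add atoms: PhNTf2, O=S(=O)(C(F)(F)F)N(c1ccccc1)S(=O)(=O)C(F)(F)F
Why: Only one free phenol is present, so sulfonylation gives the aryl triflate (the electrophilic coupling partner) cleanly.

**Step 6**
Reactants: 10 (aryl triflate); 8 (phenol)
Product: 11 fully protected bis-catechin 3'-O-3'''-ether
Conditions: Pd2(dba)3 (2.5 mol%), tBuBrettPhos (7 mol%), K3PO4 (2 equiv), toluene, 100 °C
Reagents that add atoms: none (TfOH is lost)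
Why: Buchwald–Hartwig-type Pd-catalysed C–O cross-coupling forms the hindered ortho-alkoxy diaryl ether. All oxygen atoms are protected, so C2 cannot epimerise.

**Step 7**
Reactants: 11
Product: 12 tetra-O-benzyl... i.e. hexa-O-benzyl dimer with both 4'-OH free
Conditions: TBAF (4 equiv) buffered with AcOH (4 equiv), THF, 0 °C to rt
Reagents that add atoms: none
Why: Buffered fluoride cleaves the aryl silyl ethers and leaves the benzyl ethers intact. Buffering prevents epimerisation and oxidation of the freed phenols.

**Step 8**
Reactants: 12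
Product: 13 catechin-(3'-O-3''')-afzelechin (target)
Conditions: H2 (1 atm), Pd(OH)2/C, THF/MeOH 1:1, rt, under N2
Reagents that add atoms: none
Why: Hydrogenolysis removes all six benzyl ethers. The diaryl ether, the benzylic C2–O1 bond and the C2 and C3 stereocentres survive, so the configuration set by the starting catechin is retained.

**Compound list**
1 | (+)-catechin, (2R,3S) | Oc1cc(O)c2c(c1)O[C@H](c1ccc(O)c(O)c1)[C@@H](O)C2 | starting material
2 | phenylboronic acid | OB(O)c1ccccc1 | starting material
3 | catechin 3',4'-O-phenylboronate | Oc1cc(O)c2c(c1)O[C@H](c1ccc3OB(c4ccccc4)Oc3c1)[C@@H](O)C2 | intermediate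
4 | benzyl bromide | BrCc1ccccc1 | starting material
5 | 3,5,7-tri-O-benzylcatechin 3',4'-O-phenylboronate | c1ccccc1COc1cc(OCc2ccccc2)c2c(c1)O[C@H](c1ccc3OB(c4ccccc4)Oc3c1)[C@@H](OCc1ccccc1)C2 | intermediate
6 | 3,5,7-tri-O-benzyl-(+)-catechin | c1ccccc1COc1cc(OCc2ccccc2)c2c(c1)O[C@H](c1ccc(O)c(O)c1)[C@@H](OCc1ccccc1)C2 | intermediate
7 | tert-butyldiphenylsilyl chloride | CC(C)(C)[Si](Cl)(c1ccccc1)c1ccccc1 | starting material
8 | 3,5,7-tri-O-benzyl-4'-O-TBDPS-(+)-catechin | c1ccccc1COc1cc(OCc2ccccc2)c2c(c1)O[C@H](c1ccc(O[Si](c3ccccc3)(c3ccccc3)C(C)(C)C)c(O)c1)[C@@H](OCc1ccccc1)C2 | intermediate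
9 | N-phenylbis(trifluoromethanesulfonimide) | O=S(=O)(C(F)(F)F)N(c1ccccc1)S(=O)(=O)C(F)(F)F | starting material
10 | aryl triflate of 8 | c1ccccc1COc1cc(OCc2ccccc2)c2c(c1)O[C@H](c1ccc(O[Si](c3ccccc3)(c3ccccc3)C(C)(C)C)c(OS(=O)(=O)C(F)(F)F)c1)[C@@H](OCc1ccccc1)C2 | intermediate
11 | protected diaryl ether dimer | CC(C)(C)[Si](c1ccccc1)(c1ccccc1)Oc1ccc([C@H]2Oc3cc(OCc4ccccc4)cc(OCc4ccccc4)c3C[C@@H]2OCc2ccccc2)cc1Oc1cc([C@H]2Oc3cc(OCc4ccccc4)cc(OCc4ccccc4)c3C[C@@H]2OCc2ccccc2)ccc1O[Si](c1ccccc1)(c1ccccc1)C(C)(C)C | intermediate
12 | desilylated hexa-O-benzyl dimer | Oc1ccc([C@H]2Oc3cc(OCc4ccccc4)cc(OCc4ccccc4)c3C[C@@H]2OCc2ccccc2)cc1Oc1cc([C@H]2Oc3cc(OCc4ccccc4)cc(OCc4ccccc4)c3C[C@@H]2OCc2ccccc2)ccc1O | intermediate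
13 | catechin-(3'-O-3''')-afzelechin | Oc1cc(O)c2c(c1)O[C@H](c1ccc(O)c(Oc3cc([C@H]4Oc5cc(O)cc(O)c5C[C@@H]4O)ccc3O)c1)[C@@H](O)C2 | target

**Total steps:** 8. **Longest linear sequence:** 8 (1 → 3 → 5 → 6 → 8 → 10 → 11 → 12 → 13). Compound 8 is also used as the phenol partner in Step 6.

**Three steps most likely to fail**
1. **Step 4, regioselective 4'-silylation.** The selectivity between the 3'- and 4'-OH is modest, and the wrong isomer would put the ether at C4'. Fallback: change the approach to start from (+)-afzelechin, whose B-ring ortho positions are equivalent. Block the A ring at C6/C8, borylate ortho to the 4'-O-carbamate, and oxidise half of the material to the 3'-phenol. Then couple the two halves, so no catechol differentiation is needed.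
2. **Step 6, Pd-catalysed coupling.** Both partners are ortho-alkoxy substituted, and the aryl triflate can be cleaved by phenoxide at 100 °C. Fallback: convert 10 to the arylboronic acid (Miyaura borylation, then hydrolysis) and run a room-temperature Cu(OAc)2/pyridine Chan–Lam coupling with 8.
3. **Steps 2–3, boronate-masked benzylation.** NaH may open the boronate ester and give O-benzylation on the B ring. Fallback: mask the catechol as its 3',4'-O-diphenylmethylene ketal. Benzylate, then open the ketal regioselectively with DIBAL, which gives the differentiated phenol directly and replaces Steps 3–4.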